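## Retrosynthetic overview

1. Target 33 ⇐ 31 ⇐ 29: ester and ketal cleavage; loss of one C8 ester (Krapcho) with migration of C6=C7 into conjugation as C7=C8 (abietane numbering throughout).
2. 29 ⇐ acyclic vinyl iodide 27 by a stannane-mediated radical bicyclization: C5–C6 closes ring B first, then C1–C10 closes ring A.
3. Enabling feature: the trans ring A/ring B fusion, with quaternary C10–CH3 flanked by C1 and by C5–H, is an (E)-C5=C10 trisubstituted alkene in disguise. C6=C7 next to the carboxyl-bearing C8 maps onto a C6 vinyl radical; C1–C2–C3 maps onto a 2-bromoallyl arm on the pre-set quaternary C4; the equatorial C9 side chain steers both closures.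
4. 27 ⇐ 24 ⇐ 21 ⇐ 13: C7≡C6 by ethynylation of the C8 malonate; C9–C11 by asymmetric conjugate addition of a side-chain zinc reagent (from 18) to dienylidene malonate 13.
5. 13 ⇐ enal 11 ⇐ aldehyde 9 ⇐ tiglic acid 1 + 2,3-dibromopropene 2 (enantioselective α-alkylation sets C4; then ozonolysis, Wittig, Knoevenagel).

Key step: step 10

For the chiral tetramine (step 1) and for the phosphoramidite ligand (step 7), the enantiomer that gives the configuration drawn is the one used. Centres that are destroyed later (trioxolane carbon in 8, C2 in 28, C8 in 30) are left unassigned.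

## Route

Step 1
Reactants: 1 (E)-2-methylbut-2-enoic acid (tiglic acid); 2 2,3-dibromoprop-1-ene
Product: 4 (R)-2-(2-bromoprop-2-en-1-yl)-2-methylbut-3-enoic acid, via dilithium dienediolate 3 (not isolated)
Conditions: C2-symmetric N1,N3-bis[1-phenyl-2-(piperidin-1-yl)ethyl]propane-1,3-diamine (1.05 equiv, as the single enantiomer that gives (R)-4), n-BuLi (4.0 equiv), THF, 0 °C; then 2, −78 °C; aq. HCl (tetramine recovered)
Reagents that add atoms: 2,3-dibromoprop-1-ene, C=C(Br)CBr
Why: The dienediolate of tiglic acid is alkylated at its α-carbon by the allylic bromide of 2 (the vinylic bromide is inert) inside a mixed aggregate with the chiral dilithium amide, which differentiates the enolate faces and sets the quaternary C4 centre; this is the chiral lithium amide-directed enantioselective alkylation of carboxylic acid enediolates.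

Step 2
Reactants: 4 (R)-2-(2-bromoprop-2-en-1-yl)-2-methylbut-3-enoic acid; 5 iodomethane
Product: 6 methyl (R)-2-(2-bromoprop-2-en-1-yl)-2-methylbut-3-enoate
Conditions: MeI, K2CO3, DMF, rt
Reagents that add atoms: iodomethane, CI
Why: SN2 O-methylation of the carboxylate, which avoids acyl substitution at the hindered carbonyl and leaves the quaternary centre untouched.

Step 3
Reactants: 6 methyl (R)-2-(2-bromoprop-2-en-1-yl)-2-methylbut-3-enoate; 7 ozone
Product: 9 methyl (R)-4-bromo-2-formyl-2-methylpent-4-enoate, via ozonide 8 (not isolated)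
Conditions: O3, CH2Cl2, −78 °C (indicator end point); then Me2S, −78 °C → rt
Reagents that add atoms: ozone, [O-][O+]=O
Why: Ozonolysis with reductive work-up; the monosubstituted vinyl group is much more electron-rich than the 2-bromoalkene, so titrated ozone cleaves it selectively, and the α-quaternary aldehyde cannot epimerize.

Step 4
Reactants: 9 methyl (R)-4-bromo-2-formyl-2-methylpent-4-enoate; 10 2-(triphenyl-λ5-phosphanylidene)propanal
Product: 11 methyl (2R,3E)-2-(2-bromoprop-2-en-1-yl)-2,4-dimethyl-5-oxopent-3-enoate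
Conditions: PhMe, 90 °C
Reagents that add atoms: 2-(triphenyl-λ5-phosphanylidene)propanal, CC(C=O)=P(c1ccccc1)(c1ccccc1)c1ccccc1
Why: Wittig olefination with a stabilized α-methyl ylide, which gives the (E)-trisubstituted enal (future C5=C10 with C9 trans to C4) and is compatible with the non-enolizable neopentyl aldehyde.

Step 5
Reactants: 11 methyl (2R,3E)-2-(2-bromoprop-2-en-1-yl)-2,4-dimethyl-5-oxopent-3-enoate; 12 dimethyl malonate
Product: 13 trimethyl (3E,5R)-7-bromo-3,5-dimethylocta-1,3,7-triene-1,1,5-tricarboxylate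
Conditions: piperidine (10 mol %), AcOH (10 mol %), PhH, reflux, Dean–Stark
Reagents that add atoms: dimethyl malonate, COC(=O)CC(=O)OC
Why: Knoevenagel condensation at the aldehyde carbon with azeotropic removal of water; the two esters are identical, so no new geometric issue arises.

Step 6
Reactants: 14 4-methylpent-1-en-3-one; 15 hydrogen bromide; 16 ethane-1,2-diol
Product: 18 2-(2-bromoethyl)-2-(propan-2-yl)-1,3-dioxolane, via bromoketone 17 (not isolated)
Conditions: HBr (g), CH2Cl2, 0 °C; then ethylene glycol, TsOH (cat.), PhH, reflux, Dean–Stark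
Reagents that add atoms: hydrogen bromide, Br; ethane-1,2-diol, OCCO
Why: Conjugate addition of HBr to the vinyl ketone followed by acid-catalysed ketalization, the standard route to β-bromoethyl dioxolanes that can be metalated.

Step 7
Reactants: 13 trimethyl (3E,5R)-7-bromo-3,5-dimethylocta-1,3,7-triene-1,1,5-tricarboxylate; 18 2-(2-bromoethyl)-2-(propan-2-yl)-1,3-dioxolane
Product: 21 trimethyl (2S,3E,5R)-7-bromo-3,5-dimethyl-2-{2-[2-(propan-2-yl)-1,3-dioxolan-2-yl]ethyl}octa-3,7-diene-1,1,5-tricarboxylate (abietane numbering 4R,9S), via Grignard reagent 19 (not isolated), via diorganozinc reagent 20 (not isolated)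
Conditions: 18, Mg, THF, 25 °C; ZnCl2 (0.5 equiv), then 1,4-dioxane, filter; 13, Cu(OTf)2 (3 mol %), O,O'-(1,1'-binaphthyl-2,2'-diyl) N,N-bis(1-phenylethyl)phosphoramidite (6 mol %; diastereomer with unlike axial and amine configurations, of the enantiomeric series that gives 9S in 21), PhMe, −40 → −20 °C; aq. NH4Cl
Reagents that add atoms: 2-(2-bromoethyl)-2-(propan-2-yl)-1,3-dioxolane (delivered as its zinc reagent), BrCCC1(OCCO1)C(C)C
Why: Copper–phosphoramidite-catalysed asymmetric conjugate addition of a dialkylzinc to an alkylidene malonate; 1,4-attack at C9 should prevail over 1,6-attack because C5 is shielded by the quaternary C4, and the ligand sets C9 independently of the remote C4 centre.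

Step 8
Reactants: 21 conjugate adduct (4R,9S); 22 1-[(trimethylsilyl)ethynyl]-1λ3,2-benziodoxol-3(1H)-one
Product: 24 trimethyl (4R,5E,7R)-9-bromo-5,7-dimethyl-4-{2-[2-(propan-2-yl)-1,3-dioxolan-2-yl]ethyl}deca-5,9-dien-1-yne-3,3,7-tricarboxylate, via ethynylbenziodoxolone 23 (not isolated)
Conditions: 22 (1.3 equiv), Bu4NF (1.3 equiv), THF, −78 °C → rt
Reagents that add atoms: 1-[(trimethylsilyl)ethynyl]-1λ3,2-benziodoxol-3(1H)-one, C[Si](C)(C)C#CI1OC(=O)c2ccccc12
Why: Electrophilic α-ethynylation of a 2-substituted 1,3-dicarbonyl compound with an alkynyl-λ3-iodane: fluoride desilylates 22, the resulting acetylide deprotonates the malonate, and the enolate adds to the β-carbon of 23 before loss of iodobenzoate and a 1,2-hydrogen shift; C9 is not touched (its descriptor changes only through priority).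

Step 9
Reactants: 24 alkyne triester; 25 iodine
Product: 27 trimethyl (1E,4R,5E,7R)-9-bromo-1-iodo-5,7-dimethyl-4-{2-[2-(propan-2-yl)-1,3-dioxolan-2-yl]ethyl}deca-1,5,9-triene-3,3,7-tricarboxylate, via alkenylzirconocene 26 (not isolated)
Conditions: Cp2Zr(H)Cl (1.3 equiv), THF, rt, 30 min; then I2, 0 °C
Reagents that add atoms: iodine, [I][I]
Why: syn-Hydrozirconation of the terminal alkyne places zirconium on the terminal carbon and iodinolysis proceeds with retention to give the (E)-vinyl iodide; esters, ketal, trisubstituted alkene and vinyl bromide should survive the short exposure.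

Step 10
Reactants: 27 vinyl iodide triester
Product: 29 trans-decalin triester ketal (ring B: C6=C7 alkene and geminal C8 diester; 4β-CH3, 4α-CO2Me, 5α-H, 9α-H, 10β-CH3), via bromodecalin 28 (not isolated)
Conditions: Bu3SnH (2.4 equiv, syringe pump, 8 h), AIBN (0.2 equiv in portions), PhH (0.005 M), reflux
Reagents that add atoms: none
Why: Bu3Sn• abstracts iodine from the vinyl iodide far faster than bromine from the vinyl bromide; the C6 vinyl radical attacks C5 of the (E)-C5=C10 alkene to leave a tertiary C10 radical, which adds to the CH2 terminus (C1) of the 2-bromoallyl arm to form the C1–C10 bond and ring A, and the α-bromoalkyl radical at C2 is reduced to bromide 28, whose C–Br bond is cleaved by the second equivalent of stannane. The closest known reaction type is the stannane-mediated reductive radical polyene cyclization (vinyl, acyl and alkyl radical cascades that give trans-decalins). Ring B closes 6-endo-trig (a competing 5-exo adduct is a homoallyl radical that can funnel to the same tertiary radical by the known cyclopropylcarbinyl ring expansion at low stannane concentration), and ring A closes 6-endo-trig because 5-exo attack would have to join the tertiary radical to the fully substituted, bromine-bearing C2. C5 is set relative to C9 by a chair-like transition state with the C9 side chain and the C4 group on C5 both pseudo-equatorial, which puts H5 and H9 on the same α face; C10 is set in the chair–chair closure of ring A, in which C1 bonds to the face of the C10 radical syn to H5 so that the methyl group ends up β and trans to H5, the fixed 4R centre carrying its methyl axial and its ester equatorial. The step needs chemoselective initiation, 6-endo regioselectivity twice and ring closure faster than hydrogen transfer; these are secured by the iodide/bromide rate difference, the methyl on C10, the bromine on C2, the geminal diester at C8 and slow stannane addition at high dilution.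

Step 11
Reactants: 29 trans-decalin triester ketal
Product: 31 conjugated diester ketal (C7=C8; 4β-CH3, 4α-CO2Me, 5α-H, 9α-H, 10β-CH3), via deconjugated monoester 30 (not isolated)
Conditions: LiCl (3 equiv), H2O (2 equiv), DMSO, 150 °C; then DBU (0.3 equiv), 60 °C
Reagents that add atoms: none
Why: Krapcho dealkoxycarbonylation of the allylic geminal diester (chloride demethylates one ester and the carboxylate loses CO2 through the dienolate), after which DBU moves C6=C7 into conjugation with the remaining ester as the trisubstituted C7=C8 isomer; C9–H is not acidic, and any demethylation at C4 is harmless because step 12 cleaves that ester anyway.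

Step 12
Reactants: 31 conjugated diester ketal
Product: 33 (1R,4aS,5R,8aR)-1,4a-dimethyl-5-(4-methyl-3-oxopentyl)-1,2,3,4,4a,5,8,8a-octahydronaphthalene-1,6-dicarboxylic acid (13-oxo-13,14-seco-abiet-7-ene-14,18-dioic acid; the target), via dipotassium salt 32 (not isolated)
Conditions: KOt-Bu (8 equiv), H2O (4 equiv), DMSO, 50 °C; then 2 M aq. HCl, THF, rt
Reagents that add atoms: water, O
Why: Hydroxide generated from KOt-Bu and water in DMSO saponifies the conjugated ester and the hindered equatorial C4 ester, and aqueous acid then protonates the dicarboxylate and hydrolyses the dioxolane to the isopropyl ketone; no stereocentre is epimerizable under either stage.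

## Compound list

1 | (E)-2-methylbut-2-enoic acid (tiglic acid) | C/C=C(\C)C(=O)O | starting material
2 | 2,3-dibromoprop-1-ene | C=C(Br)CBr | starting material
3 | dilithium dienediolate of 1 | [Li]OC(O[Li])=C(C)C=C | intermediate
4 | (R)-2-(2-bromoprop-2-en-1-yl)-2-methylbut-3-enoic acid | C=C(Br)C[C@@](C=C)(C)C(=O)O | intermediate
5 | iodomethane | CI | starting material
6 | methyl (R)-2-(2-bromoprop-2-en-1-yl)-2-methylbut-3-enoate | C=C(Br)C[C@@](C=C)(C)C(=O)OC | intermediate
7 | ozone | [O-][O+]=O | starting material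
8 | methyl (2R)-4-bromo-2-methyl-2-(1,2,4-trioxolan-3-yl)pent-4-enoate (ozonide, ring carbon unassigned) | C=C(Br)C[C@@](C1OCOO1)(C)C(=O)OC | intermediate
9 | methyl (R)-4-bromo-2-formyl-2-methylpent-4-enoate | C=C(Br)C[C@@](C=O)(C)C(=O)OC | intermediate
10 | 2-(triphenyl-λ5-phosphanylidene)propanal | CC(C=O)=P(c1ccccc1)(c1ccccc1)c1ccccc1 | starting material
11 | methyl (2R,3E)-2-(2-bromoprop-2-en-1-yl)-2,4-dimethyl-5-oxopent-3-enoate | C=C(Br)C[C@@](/C=C(\C)C=O)(C)C(=O)OC | intermediate
12 | dimethyl malonate | COC(=O)CC(=O)OC | starting material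
13 | trimethyl (3E,5R)-7-bromo-3,5-dimethylocta-1,3,7-triene-1,1,5-tricarboxylate | C=C(Br)C[C@@](/C=C(\C)C=C(C(=O)OC)C(=O)OC)(C)C(=O)OC | intermediate
14 | 4-methylpent-1-en-3-one | C=CC(=O)C(C)C | starting material
15 | hydrogen bromide | Br | starting material
16 | ethane-1,2-diol | OCCO | starting material
17 | 1-bromo-4-methylpentan-3-one | BrCCC(=O)C(C)C | intermediate
18 | 2-(2-bromoethyl)-2-(propan-2-yl)-1,3-dioxolane | BrCCC1(OCCO1)C(C)C | intermediate
19 | {2-[2-(propan-2-yl)-1,3-dioxolan-2-yl]ethyl}magnesium bromide | Br[Mg]CCC1(OCCO1)C(C)C | intermediate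
20 | bis{2-[2-(propan-2-yl)-1,3-dioxolan-2-yl]ethyl}zinc | CC(C)C1(OCCO1)CC[Zn]CCC1(OCCO1)C(C)C | intermediate
21 | trimethyl (2S,3E,5R)-7-bromo-3,5-dimethyl-2-{2-[2-(propan-2-yl)-1,3-dioxolan-2-yl]ethyl}octa-3,7-diene-1,1,5-tricarboxylate | CC(C)C1(OCCO1)CC[C@H](/C(C)=C/[C@@](C)(CC(Br)=C)C(=O)OC)C(C(=O)OC)C(=O)OC | intermediate
22 | 1-[(trimethylsilyl)ethynyl]-1λ3,2-benziodoxol-3(1H)-one | C[Si](C)(C)C#CI1OC(=O)c2ccccc12 | starting material
23 | 1-ethynyl-1λ3,2-benziodoxol-3(1H)-one | C#CI1OC(=O)c2ccccc12 | intermediate
24 | trimethyl (4R,5E,7R)-9-bromo-5,7-dimethyl-4-{2-[2-(propan-2-yl)-1,3-dioxolan-2-yl]ethyl}deca-5,9-dien-1-yne-3,3,7-tricarboxylate | CC(C)C1(OCCO1)CC[C@H](/C(C)=C/[C@@](C)(CC(Br)=C)C(=O)OC)C(C#C)(C(=O)OC)C(=O)OC | intermediate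
25 | iodine | [I][I] | starting material
26 | (E)-alkenylzirconocene chloride from 24 (zirconium on C6; cyclopentadienyl rings written σ-bonded) | CC(C)C1(OCCO1)CC[C@H](/C(C)=C/[C@@](C)(CC(Br)=C)C(=O)OC)C(/C=C/[Zr](Cl)(C1C=CC=C1)C1C=CC=C1)(C(=O)OC)C(=O)OC | intermediate
27 | trimethyl (1E,4R,5E,7R)-9-bromo-1-iodo-5,7-dimethyl-4-{2-[2-(propan-2-yl)-1,3-dioxolan-2-yl]ethyl}deca-1,5,9-triene-3,3,7-tricarboxylate | CC(C)C1(OCCO1)CC[C@H](/C(C)=C/[C@@](C)(CC(Br)=C)C(=O)OC)C(/C=C/I)(C(=O)OC)C(=O)OC | intermediate
28 | 2-bromo trans-decalin triester ketal (C2 epimers; otherwise as 29) | CC(C)C1(OCCO1)CC[C@H]2C(C(=O)OC)(C(=O)OC)C=C[C@@H]3[C@]2(C)CC(Br)C[C@@]3(C)C(=O)OC | intermediate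
29 | trans-decalin triester ketal: C6=C7, C8(CO2Me)2, 4β-CH3, 4α-CO2Me, 5α-H, 9α-H, 10β-CH3, C13 dioxolane | CC(C)C1(OCCO1)CC[C@H]2C(C(=O)OC)(C(=O)OC)C=C[C@@H]3[C@]2(C)CCC[C@@]3(C)C(=O)OC | intermediate
30 | deconjugated monoester ketal: C6=C7, C8H(CO2Me) as C8 epimers | CC(C)C1(OCCO1)CC[C@H]2C(C(=O)OC)C=C[C@@H]3[C@]2(C)CCC[C@@]3(C)C(=O)OC | intermediate
31 | conjugated diester ketal: C7=C8–CO2Me, 4α-CO2Me, C13 dioxolane (dimethyl ester ketal of the target) | CC(C)C1(OCCO1)CC[C@H]2C(C(=O)OC)=CC[C@@H]3[C@]2(C)CCC[C@@]3(C)C(=O)OC | intermediate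
32 | dipotassium salt of the ketal diacid | CC(C)C1(OCCO1)CC[C@H]2C(C(=O)[O-])=CC[C@@H]3[C@]2(C)CCC[C@@]3(C)C(=O)[O-].[K+].[K+] | intermediate
33 | (1R,4aS,5R,8aR)-1,4a-dimethyl-5-(4-methyl-3-oxopentyl)-1,2,3,4,4a,5,8,8a-octahydronaphthalene-1,6-dicarboxylic acid | CC(C)C(=O)CC[C@H]1C(C(=O)O)=CC[C@@H]2[C@]1(C)CCC[C@@]2(C)C(=O)O | target

## Summary and fallbacks

Total step count: 12. Longest linear sequence: 11 steps (steps 1–5 and 7–12; step 6 is a one-step branch).

Steps most likely to fail:

Step 10. What may go wrong: hydrogen transfer to the vinyl radical or to the C10 radical (including a 1,5-hydrogen shift from C11) outruns ring closure, or ring A closes with poor facial selectivity. The fallback replaces the radical manifold by a polar one. It sets out from alkyne 24 and comes back at 29. A cationic gold catalyst, [Au(P(t-Bu)2(o-biphenyl))(NCMe)]SbF6 (5 mol %), in wet CH2Cl2 buffered with 2,6-di-tert-butylpyridine, activates the alkyne for 6-endo-dig attack by C5. The C10 cation is then captured by the bromoalkene as a masked ketone (halo-olefin annulation), and hydrolysis of the α-bromo cation gives the ring A C2 ketone F1. Condensation with tosylhydrazine gives the tosylhydrazone F2, and reduction with catecholborane followed by NaOAc delivers 29.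

Step 7. What may go wrong: poor facial control at C9 by the ligand, competing uncatalysed or 1,6-addition, or sluggish transfer of the functionalized alkyl group. The fallback builds C9 by reduction and stereospecific allylic substitution. It sets out from enal 11 and comes back at 21. Grignard reagent 19 adds to the aldehyde at −78 °C to give the allylic alcohol F3 as a mixture of C9 epimers. Dess–Martin periodinane gives the enone F4. Reduction with (S)-Me-CBS oxazaborolidine and BH3·SMe2 should give the (9R)-allylic alcohol F5 by the usual large/small model. Methyl chloroformate and pyridine give the methyl carbonate F6. Tsuji–Trost alkylation with Pd(PPh3)4 and dimethyl malonate 12 in THF at 50 °C then gives 21 with net retention, attack occurring at C9 because the other allyl terminus (C5) is neopentyl.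

Step 8. What may go wrong: the hindered tertiary malonate adds too slowly to the iodane, so that the reagent decomposes first. The fallback installs the two-carbon unit as a vinyl sulfone and bypasses the alkyne. It sets out from 21 and comes back at 27. The sodium enolate (NaH, THF) adds to ethynyl p-tolyl sulfone to give the vinyl sulfone F7. Radical ipso-substitution with Bu3SnH and AIBN gives the vinylstannane F8, and iododestannylation with I2 gives 27. An E/Z mixture is acceptable because the vinyl radical of step 10 is configurationally labile.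

Further compounds
F1 | step 10 | ring A C2 ketone of the trans-decalin triester ketal | CC(C)C1(OCCO1)CC[C@H]2C(C(=O)OC)(C(=O)OC)C=C[C@@H]3[C@]2(C)CC(=O)C[C@@]3(C)C(=O)OC
F2 | step 10 | tosylhydrazone of F1 | CC(C)C1(OCCO1)CC[C@H]2C(C(=O)OC)(C(=O)OC)C=C[C@@H]3[C@]2(C)CC(=NNS(=O)(=O)c4ccc(C)cc4)C[C@@]3(C)C(=O)OC
F3 | step 7 | methyl (2R,3E)-2-(2-bromoprop-2-en-1-yl)-5-hydroxy-2,4-dimethyl-7-[2-(propan-2-yl)-1,3-dioxolan-2-yl]hept-3-enoate (C5 epimers) | CC(C)C1(OCCO1)CCC(O)/C(C)=C/[C@@](C)(CC(Br)=C)C(=O)OC
F4 | step 7 | methyl (2R,3E)-2-(2-bromoprop-2-en-1-yl)-2,4-dimethyl-5-oxo-7-[2-(propan-2-yl)-1,3-dioxolan-2-yl]hept-3-enoate | CC(C)C1(OCCO1)CCC(=O)/C(C)=C/[C@@](C)(CC(Br)=C)C(=O)OC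
F5 | step 7 | methyl (2R,3E,5R)-2-(2-bromoprop-2-en-1-yl)-5-hydroxy-2,4-dimethyl-7-[2-(propan-2-yl)-1,3-dioxolan-2-yl]hept-3-enoate | CC(C)C1(OCCO1)CC[C@H](/C(C)=C/[C@@](C)(CC(Br)=C)C(=O)OC)O
F6 | step 7 | methyl carbonate of F5 | CC(C)C1(OCCO1)CC[C@H](/C(C)=C/[C@@](C)(CC(Br)=C)C(=O)OC)OC(=O)OC
F7 | step 8 | (E)-2-(p-tolylsulfonyl)vinyl malonate derived from 21 | CC(C)C1(OCCO1)CC[C@H](/C(C)=C/[C@@](C)(CC(Br)=C)C(=O)OC)C(/C=C/S(=O)(=O)c1ccc(C)cc1)(C(=O)OC)C(=O)OC
F8 | step 8 | (E)-2-(tributylstannyl)vinyl malonate derived from F7 | CC(C)C1(OCCO1)CC[C@H](/C(C)=C/[C@@](C)(CC(Br)=C)C(=O)OC)C(/C=C/[Sn](CCCC)(CCCC)CCCC)(C(=O)OC)C(=O)OC
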